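If the target stops rising while both starting material and second substrate are still there, the enzyme has stopped working. You see this in the dawn run, where the target stands at 48 % at 6.00 h and 51 % at 12.0 h, with 0.0245 M of starting material and 0.0155 M of second substrate left by subtraction.

| flask | starting material | second substrate | free enzyme | remark | time |
|---|---|---|---|---|---|
| summer | 0.050 M | 0.015 M | 5 µM | run made earlier |  |
| dawn | 0.050 M | 0.041 M | 5 µM | run made earlier |  |
| winter | 0.050 M | 0.11 M | 5 µM | run made earlier |  |
| midnight | 0.14 M | 0.035 M | 5 µM | run made earlier |  |
| blue | 0.20 M | 0.150 M | 5.0 µM |  | 12 h |
| teal | 0.050 M | 0.150 M | 8.0 µM |  | 12 h |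
| red | 0.050 M | 0.0350 M | 5.0 µM |  | 12 h |
| violet | 0.15 M | 0.0800 M | 10 µM |  | 12 h |
| amber | 0.10 M | 0.0120 M | 10 µM |  | 12 h |
| ochre | 0.20 M | 0.100 M | 10 µM |  | 12 h |

| summer: time / h | summer: target / % | dawn: time / h | dawn: target / % | winter: time / h | winter: target / % | midnight: time / h | midnight: target / % |
|---|---|---|---|---|---|---|---|
| 2.50 | 18 | 1.00 | 25 | 1.00 | 60 | 1.00 | 7 |
| 5.00 | 14 | 3.00 | 46 | 2.00 | 97 | 2.00 | 7 |
| 8.00 | 14 | 6.00 | 48 | 3.00 | 103 | 3.00 | 2 |
| 10.0 | 13 | 8.00 | 50 | 6.00 | 100 | 6.00 | 7 |
| 12.0 | 19 | 12.0 | 51 | 12.0 | 98 | 12.0 | 7 |

(scatter of a reading: 2 percentage points)

- in percentages every species weighs as the starting material in it: one spent catalyst counts as two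
- what was read earlier has a scatter of 2 percentage points, one standard deviation
- what may be going on: starting material + free enzyme <-> first complex; first complex -> loaded enzyme + first product; second substrate + loaded enzyme <-> second complex; second complex -> free enzyme + target; starting material + loaded enzyme -> spent catalyst
- no earlier run changes the charge of free enzyme; that part of a forecast is a guess

1. the flasks put in order of amount of target, in percent of the starting material charged, best first, at 12 h (blue / teal / red / violet / amber / ochre)
2. the amount of target, in percent of the starting material charged of the flask you put first, at 12 h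
3. the amount of target, in percent of the starting material charged of the flask you put last, at 12 h

Start with one moment. Loaded enzyme has two exits: with second substrate it goes on towards target and returns as free enzyme, and with starting material it becomes spent catalyst. So target made per enzyme lost should be c·[second substrate]/[starting material], with c a constant.

Now let the comparison drift, because both amounts fall as target P forms. Summing the enzyme lost along the way gives a cost: P, plus (charge of starting material minus charge of second substrate) times ln(charge of second substrate over what is left of it). That cost equals c times the enzyme lost.

Take the dawn plateau as 0.0248 M of target and its enzyme as lost. The cost is 0.0332 M, on 5 µM of enzyme, so c is 6640: the selectivity factor, target made per enzyme lost when the two amounts are equal. The mean of the summer readings gives 6700. I assume the budget, c times the enzyme charged, grows with the charge, which no run tests.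

Teal can afford its whole charge: finishing costs 0.00945 M, less than its budget of 0.0531 M, which is 17.8 % of it. Amber has a budget of 0.0664 M. Using half of its second substrate costs 0.0670 M, so I expect about 6.00 % of target. Solved by trial, red, violet, ochre and blue fall between these two, in that order.

The forecast says teal > red > violet > ochre > blue > amber, with 100 % (96 % to 102 %) and 6 % (4.5 % to 7.8 %), on the ground that “Loaded enzyme partitions between the second substrate (turnover) and the starting material (death)”.

The flasks give teal > red > violet > ochre > blue > amber, with >99.9 % first and 6.03 % last.

    starting material + free enzyme ⇌ first complex (K = 44.2 L mol⁻¹, k = 13700 L mol⁻¹ s⁻¹)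
    first complex → loaded enzyme + first product (k = 2670 min⁻¹)
    second substrate + loaded enzyme ⇌ second complex (K = 9.70 L mol⁻¹, k = 2.82 × 10⁵ L mol⁻¹ min⁻¹)
    second complex → free enzyme + target (k = 286 min⁻¹)
    starting material + loaded enzyme → spent catalyst (k = 0.407 L mol⁻¹ min⁻¹)

In amber, going on to target outruns dying by c·[second substrate]/[starting material], which is 797 at the charge and 422 with the amounts left at 12.0 h. Amber's target comes to 603 per enzyme charged, with spent catalyst at 100 %. A neighbour of amber charged with 0.020 M of second substrate has the same budget, and using half of that charge costs 0.0655 M, which points to about 10.0 %. That neighbour gives 10.2 %.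

All runs come from a simulation for substances that don't exist.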